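| setting | Monday's | Sunday's | flask |
|---|---|---|---|
| starting material | 0.050 M | 0.050 M | 0.050 M |
| coupling partner | 3 equiv | 3 equiv | 3.00 equiv |
| second substrate | 0.13 equiv | 0.30 equiv | 0.200 equiv |
| protic impurity | 0.025 M | 0.025 M | 0.0250 M |
| remark | run made earlier | run made earlier |  |
| time |  |  | 3.0 h |

| run | time / h | target / % | starting material / % |
|---|---|---|---|
| Monday's | 0.0333 | 19.4 | 78.5 |
| Monday's | 0.0667 | 16.0 | 75.5 |
| Monday's | 0.133 | 15.8 | 70.6 |
| Monday's | 0.333 | 14.4 | 62.5 |
| Monday's | 0.667 | 12.6 | 52.9 |
| Monday's | 1.33 | 12.1 | 44.5 |
| Monday's | 3.00 | 10.7 | 40.9 |
| Sunday's | 0.0333 | 16.8 | 81.9 |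
| Sunday's | 0.0667 | 16.7 | 74.9 |
| Sunday's | 0.133 | 14.7 | 70.9 |
| Sunday's | 0.333 | 14.5 | 60.1 |
| Sunday's | 0.667 | 9.1 | 52.7 |
| Sunday's | 1.33 | 10.0 | 46.9 |
| Sunday's | 3.00 | 9.3 | 39.3 |

(readings scatter by 1 percentage point)

- the analysis behind the earlier runs scatters by 1 percentage point, standard deviation

1. time, not beyond 3.0 h, at which the flask holds most target, in min
2. the amount of target, in percent of the starting material charged, at that time
3. the first time at which target reaches 8.7%, in the same percent, in min

1. Follow the target. At the first reading it stands at 19.4% in Monday's run and 16.8% in Sunday's, at the last at 10.7% and 9.3%. So it peaks early and then sags, and starting material sags with it.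

2. Divide target by starting material and call this r. Pooling the two runs, r reads 0.226 at the first reading and 0.249 at the last. These differ by about what a scatter of 1 percentage point in each reading gives, although the runs carry 0.13 equiv and 0.30 equiv of second substrate. A ratio that holds while both species fall suggests a reversible step: starting material (A) + coupling partner (B) ⇌ target (P).

3. Take free B at the last readings as the charge less what the target holds and less the second substrate, averaged over the two runs and assumed to take one B each, 0.134 M. Then divide r by it to get K = 1.86 M⁻¹. This K, r per unit of free B, is the holding constant, the apparent equilibrium constant of the step, read from the runs.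

4. The flask is charged with 3.00 equiv of coupling partner, like both runs, so expect the same r. Counting no starting material lost by any other route, estimate a ceiling for its target as r/(1+r) of the charge: 20.0%.

5. The forecast gives 18% (16.3% to 20.5%) at 2 min (0.8 min to 3.5 min), with the asked level reached at 0.6 min (0.2 min to 1.3 min). It reads: “The maximum is therefore very early, near the first sampling point.” My estimated ceiling stands higher than that peak, but it is an estimate read from scattered readings, not a forecast of the peak.

6. The flask gives 17.4% at 2.61 min and passes the asked level at 0.359 min, each inside the forecast's range.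

    starting material + coupling partner ⇌ target (K = 1.71 M⁻¹, k = 0.0370 M⁻¹ s⁻¹)
    second substrate + coupling partner → second product (k = 0.204 M⁻¹ s⁻¹)
    starting material + protic impurity → quenched substrate (k = 0.0162 M⁻¹ s⁻¹)

7. Watch r. In the run without the falling back of target, the highest target climbs from 17.4% to 92.1%, the largest single effect on that value. At 3.00 h the flask keeps 90.2% of its coupling partner, so K gives r = 0.251, and the flask shows 0.231. In the neighbour flask with 0.750 equiv of coupling partner, 70.4% of that charge is left at 3.00 h, so K gives r = 0.0491, and that neighbour shows 0.0452.

(All runs were generated by integration for an exercise.)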